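**The task.** Feeding costs time. Elm gets J by a steady feed, oak gets E by a steady feed, and alder gets everything at the start.

| setting | Tuesday's | Thursday's | Wednesday's | Saturday's | elm | alder | oak |
|---|---|---|---|---|---|---|---|
| E | 0.078 M | 0.039 M | 0.058 M | 0.078 M | 0.078 M | 0.078 M | 0.078 M (fed, over 2.0 min) |
| J | 0.14 M | 0.14 M | 0.14 M | 0.070 M | 0.140 M (fed, over 2.0 min) | 0.140 M | 0.140 M |
| Q | 0.101 M | 0.101 M | 0.101 M | 0.101 M | 0.101 M | 0.101 M | 0.101 M |
| remark | run made earlier | run made earlier | run made earlier | run made earlier | all else is in the flask from the start; the feed brings no volume worth counting | everything together at the start | all else is in the flask from the start; the feed brings no volume worth counting |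
| time |  |  |  |  | 3.0 min | 3.0 min | 3.0 min |

| run | time / min | G / % |
|---|---|---|
| Tuesday's | 0.250 | 1.8 |
| Tuesday's | 0.833 | 16.2 |
| Tuesday's | 1.33 | 29.6 |
| Tuesday's | 2.00 | 41.0 |
| Tuesday's | 3.00 | 54.7 |
| Thursday's | 0.250 | 2.3 |
| Thursday's | 0.500 | 8.4 |
| Thursday's | 1.00 | 23.3 |
| Thursday's | 2.00 | 44.0 |
| Thursday's | 4.00 | 65.1 |
| Wednesday's | 0.250 | 1.4 |
| Wednesday's | 0.500 | 7.3 |
| Wednesday's | 1.00 | 22.0 |
| Wednesday's | 2.00 | 43.6 |
| Wednesday's | 4.00 | 62.9 |
| Saturday's | 0.250 | 1.3 |
| Saturday's | 0.500 | 3.7 |
| Saturday's | 1.00 | 12.6 |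
| Saturday's | 2.00 | 23.3 |
| Saturday's | 4.00 | 37.5 |

(readings scatter by 0.5 percentage points)

- Q is a solid; its amount is given per volume of the solution
- the numbers in the tables scatter by 0.5 percentage points (one standard deviation)
- steps under discussion: Z + X -> G; E + J -> X; E + Z -> L; Q <-> Z
- at the start none of Q is in solution

* the flask that comes out highest in amount of G, in percent of the E charged, or "all alike" when all lie within 1.5 percentage points (elm / alder / oak / all alike)
* G at the end, in percent of the E charged, elm
* G at the end, in percent of the E charged, alder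
* G at the end, in percent of the E charged, oak

**What matters.** At 2.00 min, cutting E from 0.078 M to 0.039 M moves G from 41.0% to 44.0%, a shift of 3 percentage points. So I take the E charge as a small lever on G in percent at this reading. Cutting J from 0.14 M to 0.070 M moves it further, to 23.3%, a shift of 18 points. Going on to 3.00 min lifts Tuesday's G by 14 points. Q is 0.101 M in each run, so the runs do not say what it is worth. The number to know well is how long E and J have shared the flask.

**Mean age.** A steady feed arrives on average 1.00 min late. At 3.0 min that leaves 2.00 min: the mean age a, the reading time less the mean lateness of the feed. It serves for both elm and oak.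

**My reckoning.** I read elm and oak off Tuesday's run at a = 2.00 min, which gives 41.0% for each. Alder is Tuesday's run at 3.00 min, 54.7%, which is higher by more than the margin.

**The forecast.** It puts alder highest, at 54.8% (53.5% to 56%), with oak at 43% (38% to 47%) and elm at 40% (35% to 45%). Unlike my level pair, it sets elm below oak, saying “J is low early, so E leaks to L”.

**The outcome.** Alder comes out highest at 53.9%, with oak at 40.1% and elm at 38.2%.

    Z + X → G (k = 1.39 L mol⁻¹ s⁻¹)
    E + J → X (k = 0.0482 L mol⁻¹ s⁻¹)
    E + Z → L (k = 0.0453 L mol⁻¹ s⁻¹)
    Q ⇌ Z, rate k4*(cs4 - [Z]) while solid is left; crystals form when [Z] > cs4 (solubility = 47.0 mM, k = 0.0530 s⁻¹)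

**Age applied.** Oak lies 0.90 points under the reading at 2.00 min, and elm lies 2.8 points under it, with L at 20.9% in elm against 13.9% in oak. In elm, the rate at which E turns into X over the rate at which E turns into L stands at 1.2 at 0.681 min and reaches 2.7 at 3.00 min. Elm read at 12 min has a mean age of 11.0 min and holds E at 1.57% and G at 68.0%.

The data were generated by integration for substances that don't exist.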